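## Analysis of the target

The target 15 is an isoflavone: a 4H-chromen-4-one in which benzo ring A is fused to γ-pyranone ring C, with a 2,3,4,6-tetramethoxyphenyl ring B on C3 and free hydroxyl groups at C5 and C7. It has no stereocentre and no double bond of defined geometry. The C3–C1' axis is flanked by two methoxy groups on ring B but only by H–C2 and the C4 carbonyl on ring C, so it is not treated as a stereogenic element. All selectivity questions are therefore questions of regiochemistry and chemoselectivity.

Three parts of the molecule are sensitive:
- C2 is the β-carbon of a vinylogous ester. Hydroxide or alkoxide can add there and open ring C, with loss of C2 as formate if water is present.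
- Ring B is a very electron-rich arene with one free position (C5'), so it is exposed to electrophiles and oxidants.
- The C2=C3 bond can be hydrogenated.

The first difficulty is that six oxygen substituents are present but only the two on ring A are free. Global demethylation is excluded, so the ring A oxygens must arrive differentiated from the four methyl ethers of ring B. The second difficulty is congestion at C3, whose aryl group has both ortho positions substituted, so any bond made to C3 forms next to a twisted, bulky ring.

The strategy rests on one feature. The three oxygen atoms on ring A, at C5, C7 and C8a (O1), are each ortho or para to C4a, the carbon that carries the C4 carbonyl. Every one of these C–O bonds can therefore be made by displacing an acyl-activated fluoride, and a 2,4,6-trifluorobenzoyl unit maps exactly onto C4 and C4a–C8a.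

## Retrosynthetic reasoning

**15 to 14.** The two phenolic O–H bonds are traced back to benzyl ethers in 14. Benzyl is chosen because hydrogenolysis leaves the four methyl ethers of ring B untouched, which no demethylating reagent could guarantee. The forward step must cleave two O–benzyl bonds without reducing C2=C3.

**14 to 12 and 13.** The C5–O and C7–O bonds are cut back to C–F bonds in 12, with the oxygen supplied by alcohol 13. The cut is made here because C5 is ortho and C7 para to the C4 carbonyl, so both positions are activated for addition–elimination. Ring A then needs no oxygenated starting material, and the oxygens arrive already protected. The forward reaction must achieve two displacements without lasting damage to the pyranone.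

**12 to 8 and 9 (key disconnection).** Ring C is opened at O1–C8a and at C3–C4. Cutting C3–C4 separates the molecule into an acyl electrophile 9 and a carbon nucleophile 8 of matching polarity. Cutting O1–C8a uses the third activated position of the same aroyl unit, and its two ortho fluorides are equivalent, so no regiochemical choice arises. A cut at C3–C1' was not taken: it would require cross-coupling of a 3-halochromone with an aryl metal blocked at both ortho positions, which is a hindered coupling. The forward process must acylate 8 at its aryl-bearing carbon to give 10, exchange the amine for an enol oxygen to give 11 (O1 comes from the aqueous hydrolysis), and close the ring by intramolecular fluoride displacement.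

**8 to 6 and 7.** The enamine C–N bond is cut to aldehyde 6 and amine 7. The condensation can give only one enamine because 6 has a single enolisable position.

**6 to 5.** The aldehyde is traced to enol ether 5, a masked and more stable form of the same oxidation level. Hydrolysis releases 6 only when it is needed.

**5 to 3 and 4.** The C=C bond of 5 is cut by a Wittig disconnection into aldehyde 3 and phosphonium salt 4. This adds the one carbon that becomes C2 of the target.

**3 to 1.** The formyl C–C bond is cut to give arene 1, through iminium salt 2. The two free positions of 1 are equivalent and each lies between two methoxy groups, so electrophilic formylation can give only 3.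

## Alternatives that were turned down

**Alternative 1:** Ring C is disconnected at O1–C2 and C4–C4a of a coumarin isomer, so that the carbon destined to be C2 is carried as a lactone carbonyl. In the forward direction the symmetrical phenol A1 (3,5-bis(benzyloxy)phenol) and the arylmalonate A2 would be heated in a high-boiling solvent. Transesterification at the phenol oxygen followed by intramolecular C-acylation ortho to it would give the 4-hydroxycoumarin A3.
- For it: two ring bonds form in one metal-free operation, and the symmetry of A1 removes any regiochemical question. Both ring A oxygens arrive benzyl-protected, so no nucleophile is ever used on a base-labile pyranone. On that last point it is stronger than the chosen route.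
- Against it: A3 has the carbonyl on the wrong carbon. Reaching 15 needs selective O-alkylation of the ambident 4-hydroxycoumarin, partial hydride reduction of the lactone, acid-promoted elimination to the chromone, and then debenzylation. That is four steps after the key step, two of them with open selectivity questions. A2 is itself hard to make because its aryl group is blocked at both ortho positions, and the thermal condensation runs at temperatures near the limit for benzyl aryl ethers.
- Comparison: the chosen strategy closes ring C directly at the correct oxidation level from a purchasable acid chloride, and accepts two fluoride displacements on the chromone in exchange.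

**Alternative 2:** Both bonds to C4 (C4a–C4 and C4–C3) are cut and C4 is traced to carbon monoxide A5. The partners are the aryl iodide A4 (2-iodo-1,3,5-tris(benzyloxy)benzene) and enol ether 5 of the chosen route. In the forward direction zerovalent palladium would insert into the C–I bond of A4 and take up A5 to give an acylpalladium species. This would have to add across the C=C bond of 5 with the acyl group going to the aryl-bearing carbon, and β-hydride elimination would then give enone A6. Debenzylation and acid would close ring C with loss of the enol ether methoxy group.
- For it: three components converge in one step, it shares 5 with the chosen route, and A6 holds every heavy atom of 15 at the right oxidation level. Its step count would be equal to or one lower than that of the chosen route, so on step economy it is at least as good.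
- Against it: the key step asks an acylpalladium to insert into a 1,2-disubstituted, electron-rich alkene, with the acyl group placed next to a ring blocked at both ortho positions. Enol ethers tend to take the migrating group at the oxygen-bearing carbon, and internal alkenes are poor partners in intermolecular carbonylative Heck reactions. A4 is also blocked at both ortho positions, so oxidative addition and uptake of A5 would be slow, and direct coupling without A5 or decarbonylation would compete.
- Comparison: the chosen route makes the same C3–C4 bond by an uncatalysed polar acylation whose regiochemistry is fixed by the enamine. It gives up convergence for predictability.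

**Alternative 3:** Ring A is disconnected at C4a–C5 and C8–C8a and built last by a [4+2] cycloaddition onto a preformed ring C. In the forward direction the electron-rich diene A8 (1,1-dimethoxy-3-(trimethylsilyloxy)buta-1,3-diene) would add to the nitro-bearing C=C bond of nitropyranone A7. The terminal methylene of A8 would bond to the carbon β to the nitro group and the ketene acetal carbon to the nitro-bearing carbon. Loss of the nitro group and of one methoxy group would aromatise ring A to give A9, which has the 7-hydroxyl free and a 5-methoxy group. Chelation-assisted Lewis acid cleavage of that peri methyl ether would finish the synthesis.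
- For it: the oxygenation pattern of ring A follows from the polarity of both partners. The endgame is a single well-precedented selective demethylation with no protecting groups on ring A, which is shorter and gentler than the two-step endgame of the chosen route.
- Against it: A7 is the real problem. Nitration of a 3-arylpyranone would go to the far more electron-rich ring B at C5', so A7 would have to be assembled from acyclic nitro-containing precursors over several steps without close precedent. A7 also carries a second enone C=C bond, and A8 is moisture-sensitive.
- Comparison: the chosen route buys ring A complete as an acid chloride and puts its risk into one acylation–cyclisation sequence rather than into the preparation of a dienophile.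

Key step: step 5

Remark on the chemistry: compounds 1, 4, 7, 9 and 13 are taken as purchasable. Enol ether 5 is expected as an E/Z mixture and is used as such, because both isomers hydrolyse to the same aldehyde.

## Route

Step 1
Reactants: 1 1,2,3,5-tetramethoxybenzene
Product: 3 2,3,4,6-tetramethoxybenzaldehyde, via aryl iminium salt 2 (not isolated)
Conditions: POCl3 (1.2 equiv), DMF, 0 °C to 60 °C; then ice/H2O
Reagents that add atoms: N,N-dimethylformamide, CN(C)C=O; water, O
Why: Vilsmeier–Haack formylation; the two free positions of 1 are equivalent and each is ortho, ortho and para to methoxy groups, so a single iminium salt 2 should form, and it is hydrolysed to 3 on aqueous quench.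

Step 2
Reactants: 3 2,3,4,6-tetramethoxybenzaldehyde; 4 (methoxymethyl)triphenylphosphonium chloride
Product: 5 1,2,3,5-tetramethoxy-4-(2-methoxyethenyl)benzene (E/Z mixture)
Conditions: 4 (1.4 equiv), KOtBu (1.4 equiv), THF, 0 °C to rt
Reagents that add atoms: (methoxymethyl)triphenylphosphonium chloride 4, COC[P+](c1ccccc1)(c1ccccc1)c1ccccc1.[Cl-]
Why: Wittig methoxymethylenation; the small, non-stabilised ylide should add even to this electron-rich benzaldehyde with both ortho positions substituted, and the alkene geometry is irrelevant for the next step.

Step 3
Reactants: 5 1,2,3,5-tetramethoxy-4-(2-methoxyethenyl)benzene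
Product: 6 2-(2,3,4,6-tetramethoxyphenyl)acetaldehyde
Conditions: 3 M aq. HCl, THF, 40 °C; extracted and used crude at once
Reagents that add atoms: water, O
Why: Acid-catalysed enol ether hydrolysis (protonation at the aryl-bearing carbon, addition of water to the oxocarbenium ion, loss of methanol); the aryl methyl ethers are stable to dilute acid.

Step 4
Reactants: 6 2-(2,3,4,6-tetramethoxyphenyl)acetaldehyde; 7 morpholine
Product: 8 (E)-4-[2-(2,3,4,6-tetramethoxyphenyl)ethenyl]morpholine
Conditions: 7 (1.5 equiv), 4 Å molecular sieves, toluene, rt to 50 °C; filtered, concentrated, used without chromatography
Reagents that add atoms: morpholine 7, C1COCCN1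
Why: Enamine condensation of an aldehyde with a secondary amine, driven by removal of water; 6 has only one enolisable position, and the E isomer is the thermodynamic product, although the geometry does not matter for the acylation.

Step 5
Reactants: 8 (E)-4-[2-(2,3,4,6-tetramethoxyphenyl)ethenyl]morpholine; 9 2,4,6-trifluorobenzoyl chloride
Product: 12 5,7-difluoro-3-(2,3,4,6-tetramethoxyphenyl)chromen-4-one, via morpholino enaminone 10 (not isolated), via hydroxymethylene ketone 11 (not isolated)
Conditions: 9 (1.1 equiv), Et3N (1.5 equiv), CH2Cl2, 0 °C to rt; then 1 M aq. HCl, THF, rt, organic phase washed with dilute acid and concentrated; then K2CO3 (2 equiv), dry DMF, rt to 50 °C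
Reagents that add atoms: 2,4,6-trifluorobenzoyl chloride 9, O=C(Cl)c1c(F)cc(F)cc1F; water, O
Why: Enamine 8 is a carbon nucleophile at its aryl-bearing β-carbon; addition to the carbonyl of 9, loss of chloride and deprotonation of the iminium ion by Et3N should give the vinylogous amide 10 and with it the C3–C4 bond (Stork-type enamine acylation, in which any N-acylation is reversible and drains to the C-acyl product). Aqueous acid protonates 10, water adds at the iminium carbon and morpholine leaves, so the oxygen that becomes O1 is delivered by water and 11 results as its chelated enol; the acid wash removes morpholine before any base is added, so no amine is present to attack the fluoroarene. K2CO3 in DMF then forms the delocalised enolate of 11, which can rotate about C2–C3 and C3–C4 until the formyl-derived oxygen lies over C8a; attack there gives a Meisenheimer anion stabilised by the ortho C4 carbonyl and the two remaining fluorines, and loss of fluoride forms O1–C8a. The closest known reaction type is the Grohe cycloacylation used for 4-quinolones, together with its oxygen counterpart, the base-mediated closure of 2-fluoroaryl 1,3-dicarbonyl compounds to chromones. Ring C closes as a six-membered ring by intramolecular addition–elimination at an aromatic carbon (6-exo-trig in the addition step); closure through the ketone oxygen or through C3 would give a four-membered ring and should not compete. No stereocentre is formed, and the C=C geometry of 10 is erased on hydrolysis. The step needs acylation at carbon and not nitrogen, which the enamine polarity secures, and a single site of ring closure, which the symmetry of the aroyl group secures (the two ortho fluorides are equivalent and the para fluoride is out of reach); the small ortho fluorines also let the acid chloride approach the hindered β-carbon.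

Step 6
Reactants: 12 5,7-difluoro-3-(2,3,4,6-tetramethoxyphenyl)chromen-4-one; 13 benzyl alcohol
Product: 14 5,7-bis(benzyloxy)-3-(2,3,4,6-tetramethoxyphenyl)chromen-4-one
Conditions: 13 (2.4 equiv), NaH (2.3 equiv), dry DMF, 0 °C to rt, then 50 °C if needed; AcOH quench
Reagents that add atoms: benzyl alcohol 13, OCc1ccccc1
Why: Twofold SNAr; C7–F is para and C5–F ortho to the C4 carbonyl, so both Meisenheimer intermediates are carbonyl-stabilised and fluoride is the best leaving group for this mechanism. Addition of the alkoxide at C2 is reversible in the absence of water, and the acidic quench should reclose any ring-opened β-benzyloxy enone to the chromone.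

Step 7
Reactants: 14 5,7-bis(benzyloxy)-3-(2,3,4,6-tetramethoxyphenyl)chromen-4-one
Product: 15 5,7-dihydroxy-3-(2,3,4,6-tetramethoxyphenyl)chromen-4-one
Conditions: H2 (1 atm), 10% Pd/C, EtOAc/MeOH, rt; stopped after uptake of two equivalents of H2
Reagents that add atoms: none
Why: Hydrogenolysis of two benzyl aryl ethers over Pd/C, to which the four methyl ethers are inert. The C2=C3 bond is trisubstituted, part of a vinylogous ester and shielded by the twisted ring B, so it should be reduced much more slowly than the benzyl C–O bonds are cleaved.

## Compound list

1 | 1,2,3,5-tetramethoxybenzene | COc1cc(OC)c(OC)c(OC)c1 | starting material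
2 | N-methyl-N-[(2,3,4,6-tetramethoxyphenyl)methylidene]methanaminium dichlorophosphate | COc1cc(OC)c(C=[N+](C)C)c(OC)c1OC.[O-]P(Cl)(Cl)=O | intermediate (not isolated)
3 | 2,3,4,6-tetramethoxybenzaldehyde | COc1cc(OC)c(C=O)c(OC)c1OC | intermediate
4 | (methoxymethyl)triphenylphosphonium chloride | COC[P+](c1ccccc1)(c1ccccc1)c1ccccc1.[Cl-] | starting material
5 | 1,2,3,5-tetramethoxy-4-(2-methoxyethenyl)benzene (E/Z mixture, geometry not defined) | COC=Cc1c(OC)cc(OC)c(OC)c1OC | intermediate
6 | 2-(2,3,4,6-tetramethoxyphenyl)acetaldehyde | COc1cc(OC)c(CC=O)c(OC)c1OC | intermediate
7 | morpholine | C1COCCN1 | starting material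
8 | (E)-4-[2-(2,3,4,6-tetramethoxyphenyl)ethenyl]morpholine | COc1cc(OC)c(/C=C/N2CCOCC2)c(OC)c1OC | intermediate
9 | 2,4,6-trifluorobenzoyl chloride | O=C(Cl)c1c(F)cc(F)cc1F | starting material
10 | 3-(morpholin-4-yl)-2-(2,3,4,6-tetramethoxyphenyl)-1-(2,4,6-trifluorophenyl)prop-2-en-1-one (C=C geometry not defined) | COc1cc(OC)c(C(=CN2CCOCC2)C(=O)c2c(F)cc(F)cc2F)c(OC)c1OC | intermediate (not isolated)
11 | (Z)-3-hydroxy-2-(2,3,4,6-tetramethoxyphenyl)-1-(2,4,6-trifluorophenyl)prop-2-en-1-one (chelated enol of the β-keto aldehyde) | COc1cc(OC)c(/C(=C/O)C(=O)c2c(F)cc(F)cc2F)c(OC)c1OC | intermediate (not isolated)
12 | 5,7-difluoro-3-(2,3,4,6-tetramethoxyphenyl)chromen-4-one | COc1cc(OC)c(-c2coc3cc(F)cc(F)c3c2=O)c(OC)c1OC | intermediate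
13 | benzyl alcohol | OCc1ccccc1 | starting material
14 | 5,7-bis(benzyloxy)-3-(2,3,4,6-tetramethoxyphenyl)chromen-4-one | COc1cc(OC)c(-c2coc3cc(OCc4ccccc4)cc(OCc4ccccc4)c3c2=O)c(OC)c1OC | intermediate
15 | 5,7-dihydroxy-3-(2,3,4,6-tetramethoxyphenyl)chromen-4-one | COc1cc(OC)c(-c2coc3cc(O)cc(O)c3c2=O)c(OC)c1OC | target

## Step count and least certain steps

Total step count: 7. Longest linear sequence: 7 steps (1 to 15).

**Step 5 (key step).** The most likely failure is slow or incomplete C-acylation, because the β-carbon of 8 sits next to a twisted ring with both ortho positions substituted. Reversible N-acylation would then leave the enamine exposed to adventitious hydrolysis. A second risk is deformylation of 11 if base meets it while water is still present. The fallback changes to the deoxybenzoin approach, which needs neither the enamine nor fluoride displacement. It sets out from aldehyde 6 and comes back to the route at target 15. Aldehyde 6 would be oxidised (NaClO2, NaH2PO4, excess 2-methyl-2-butene as chlorine scavenger, t-BuOH/H2O) to 2-(2,3,4,6-tetramethoxyphenyl)acetic acid F1. F1 would acylate phloroglucinol in BF3·OEt2 at about 80 °C to give 2-(2,3,4,6-tetramethoxyphenyl)-1-(2,4,6-trihydroxyphenyl)ethan-1-one F2. Treatment of F2 with DMF, BF3·OEt2 and MsCl would insert C2 and close ring C to 15.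

**Step 6.** Two processes may interfere. Benzyloxide may add at C2 and open the pyranone, and this becomes irreversible if traces of water allow deformylation. The second displacement may also be slow, because the first benzyloxy group makes ring A more electron-rich and the temperature then has to be raised. The fallback moves the exchange of fluoride for oxygen to a stage where no pyranone exists and closes ring C by the classical enaminone route. It sets out from enaminone 10, isolated after the acylation stage of step 5, and comes back at target 15. Heating 10 with excess NaOBn (from 13 and NaH) in DMSO should displace all three fluorides and give 3-(morpholin-4-yl)-2-(2,3,4,6-tetramethoxyphenyl)-1-[2,4,6-tris(benzyloxy)phenyl]prop-2-en-1-one F3. The vinylogous amide is a weaker activator, so forcing conditions are expected, but it has no base-labile ring. Hydrogenolysis over Pd/C would free the phenols to give 3-(morpholin-4-yl)-2-(2,3,4,6-tetramethoxyphenyl)-1-(2,4,6-trihydroxyphenyl)prop-2-en-1-one F4. Brief treatment of F4 with HCl in MeOH would close ring C by conjugate addition of an ortho phenol and loss of morpholine, giving 15. In this variant O1 comes from benzyl alcohol.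

**Step 3.** The electron-rich arylacetaldehyde 6 may undergo self-aldol condensation or air oxidation under the acidic hydrolysis or on standing, and hydrolysis of the styryl enol ether may be sluggish. The fallback avoids the free aldehyde altogether by a Horner–Wittig enamine synthesis. It sets out from aldehyde 3 and comes back at enamine 8. (Morpholin-4-ylmethyl)diphenylphosphine oxide F5, made by condensation of diphenylphosphine oxide, paraformaldehyde and morpholine, would be lithiated with n-BuLi in THF at −78 °C and added to 3. This gives 2-(diphenylphosphoryl)-2-(morpholin-4-yl)-1-(2,3,4,6-tetramethoxyphenyl)ethan-1-ol F6 as a mixture of diastereomers. KOtBu in THF would then eliminate diphenylphosphinate and give 8; steps 2 to 4 are bypassed.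

**Step 7.** Over-reduction of C2=C3 to the isoflavanone may accompany cleavage of the second benzyl ether if the catalyst is too active or the reaction runs too long. The fallback changes the protecting group so that no hydrogenation is needed. It sets out from 12 and comes back at target 15. The displacement of step 6 would be run with 4-methoxybenzyl alcohol in place of 13 to give 5,7-bis[(4-methoxyphenyl)methoxy]-3-(2,3,4,6-tetramethoxyphenyl)chromen-4-one F7. TFA in CH2Cl2 at 0 °C, with 1,3,5-trimethoxybenzene as cation trap, would then release 15.

## Further compounds

F1 | step 5 | 2-(2,3,4,6-tetramethoxyphenyl)acetic acid | COc1cc(OC)c(CC(=O)O)c(OC)c1OC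
F2 | step 5 | 2-(2,3,4,6-tetramethoxyphenyl)-1-(2,4,6-trihydroxyphenyl)ethan-1-one | COc1cc(OC)c(CC(=O)c2c(O)cc(O)cc2O)c(OC)c1OC
F3 | step 6 | 3-(morpholin-4-yl)-2-(2,3,4,6-tetramethoxyphenyl)-1-[2,4,6-tris(benzyloxy)phenyl]prop-2-en-1-one (C=C geometry not defined) | COc1cc(OC)c(C(=CN2CCOCC2)C(=O)c2c(OCc3ccccc3)cc(OCc3ccccc3)cc2OCc2ccccc2)c(OC)c1OC
F4 | step 6 | 3-(morpholin-4-yl)-2-(2,3,4,6-tetramethoxyphenyl)-1-(2,4,6-trihydroxyphenyl)prop-2-en-1-one (C=C geometry not defined) | COc1cc(OC)c(C(=CN2CCOCC2)C(=O)c2c(O)cc(O)cc2O)c(OC)c1OC
F5 | step 3 | (morpholin-4-ylmethyl)diphenylphosphine oxide | O=P(CN1CCOCC1)(c1ccccc1)c1ccccc1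
F6 | step 3 | 2-(diphenylphosphoryl)-2-(morpholin-4-yl)-1-(2,3,4,6-tetramethoxyphenyl)ethan-1-ol (mixture of diastereomers) | COc1cc(OC)c(C(O)C(N2CCOCC2)P(=O)(c2ccccc2)c2ccccc2)c(OC)c1OC
F7 | step 7 | 5,7-bis[(4-methoxyphenyl)methoxy]-3-(2,3,4,6-tetramethoxyphenyl)chromen-4-one | COc1cc(OC)c(-c2coc3cc(OCc4ccc(OC)cc4)cc(OCc4ccc(OC)cc4)c3c2=O)c(OC)c1OC
A1 | alternative 1 | 3,5-bis(benzyloxy)phenol | Oc1cc(OCc2ccccc2)cc(OCc2ccccc2)c1
A2 | alternative 1 | dimethyl 2-(2,3,4,6-tetramethoxyphenyl)malonate | COC(=O)C(C(=O)OC)c1c(OC)cc(OC)c(OC)c1OC
A3 | alternative 1 | 5,7-bis(benzyloxy)-4-hydroxy-3-(2,3,4,6-tetramethoxyphenyl)chromen-2-one | COc1cc(OC)c(-c2c(O)c3c(OCc4ccccc4)cc(OCc4ccccc4)cc3oc2=O)c(OC)c1OC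
A4 | alternative 2 | 2-iodo-1,3,5-tris(benzyloxy)benzene | Ic1c(OCc2ccccc2)cc(OCc2ccccc2)cc1OCc1ccccc1
A5 | alternative 2 | carbon monoxide | [C-]#[O+]
A6 | alternative 2 | (E)-3-methoxy-2-(2,3,4,6-tetramethoxyphenyl)-1-[2,4,6-tris(benzyloxy)phenyl]prop-2-en-1-one | CO/C=C(\c1c(OC)cc(OC)c(OC)c1OC)C(=O)c1c(OCc2ccccc2)cc(OCc2ccccc2)cc1OCc1ccccc1
A7 | alternative 3 | 3-nitro-5-(2,3,4,6-tetramethoxyphenyl)-4H-pyran-4-one | COc1cc(OC)c(-c2cocc([N+](=O)[O-])c2=O)c(OC)c1OC
A8 | alternative 3 | 1,1-dimethoxy-3-(trimethylsilyloxy)buta-1,3-diene | COC(OC)=CC(=C)O[Si](C)(C)C
A9 | alternative 3 | 7-hydroxy-5-methoxy-3-(2,3,4,6-tetramethoxyphenyl)chromen-4-one | COc1cc(O)cc2occ(-c3c(OC)cc(OC)c(OC)c3OC)c(=O)c12
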